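The ten-membered carbocycle is disconnected at its only olefin, the cis C5=C6 bond (germacrane numbering) flanked by the allylic methines C4 and C7. A ring-closing metathesis forges this bond last, on a diene whose two vinyl-terminated arms sit trans on C10 and C1 of the finished dihydropyran–acylfilicinic acid bicycle; it creates the ring and the Z olefin but no stereocentre. All four stereocentres are therefore set beforehand in open-chain chemistry: C7 by Shi epoxidation and vinylcuprate opening of geranyl acetate, C10 and C1 by Sharpless epoxidation and anti opening with a C4-stereodefined Grignard reagent from citronellyl bromide. The pyran is then annulated onto isobutyrylfilicinic acid.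

Key step: step 10

Remark: terpenoid carbons are numbered as in germacrane (C1–C10 ring, C11 carbinol carbon), the pyran methylene is C1′, and the acylphloroglucinol unit is drawn in the dienol–ketone tautomer of the target.

Step 1
Reactants: 1 geranyl acetate
Product: 3 (R)-6,7-epoxygeraniol, via (R)-6,7-epoxygeranyl acetate 2 (not isolated)
Conditions: D-fructose-derived Shi ketone (30 mol%), Oxone (KHSO5), K2CO3, Bu4NHSO4, MeCN–CH2(OMe)2–aq. borate buffer, 0 °C; then K2CO3 (cat.), MeOH, rt
Reagents that add atoms: potassium peroxymonosulfate from Oxone ([K+].[O-]S(=O)(=O)OO)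
Why: Shi asymmetric epoxidation followed by base-catalysed transesterification: the fructose-derived dioxirane should attack only the electron-rich 6,7-olefin (the 2,3-olefin is deactivated by the allylic acetate) through the spiro transition state that gives the 6R epoxide, and methanolysis then frees the allylic alcohol without touching the epoxide.

Step 2
Reactants: 3 (R)-6,7-epoxygeraniol
Product: 4 (2E,6R)-6-ethenyl-3,7-dimethyloct-2-ene-1,7-diol
Conditions: CH2=CHMgBr (4 equiv), CuBr·SMe2 (20 mol%), THF, −30 → 0 °C; aq. NH4Cl
Reagents that add atoms: vinylmagnesium bromide (C=C[Mg]Br)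
Why: Copper-catalysed Grignard opening of a trisubstituted epoxide: the vinylcuprate attacks the secondary epoxide carbon in SN2 fashion with inversion, which turns the 6R epoxide into the R-configured vinyl-bearing carbon (future C7) and frees the tertiary C11 alcohol.

Step 3
Reactants: 4 (2E,6R)-6-ethenyl-3,7-dimethyloct-2-ene-1,7-diol
Product: 5 [(2R,3R)-3-[(3R)-3-ethenyl-4-hydroxy-4-methylpentyl]-3-methyloxiran-2-yl]methanol
Conditions: Ti(OiPr)4 (20 mol%), D-(−)-diethyl tartrate (24 mol%), t-BuOOH (2 equiv), 4 Å molecular sieves, CH2Cl2, −20 °C
Reagents that add atoms: tert-butyl hydroperoxide (CC(C)(C)OO)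
Why: Sharpless asymmetric epoxidation: the titanium tartrate complex binds the primary allylic alcohol and, with the D-(−)-tartrate, delivers oxygen to the face of the (E)-trisubstituted olefin that gives the 2R,3R epoxy alcohol (future C1 and C10) under reagent control, while the isolated vinyl group is not epoxidised.

Step 4
Reactants: 6 (R)-citronellyl bromide
Product: 7 (4R)-6-bromo-4-methylhexanal
Conditions: O3, CH2Cl2, −78 °C; then PPh3, −78 °C → rt
Reagents that add atoms: ozone ([O-][O+]=O)
Why: Ozonolysis with reductive work-up cleaves the only olefin to the aldehyde and leaves the remote methyl-bearing stereocentre and the primary bromide untouched.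

Step 5
Reactants: 7 (4R)-6-bromo-4-methylhexanal
Product: 8 (3S)-5-bromo-3-methylpent-1-ene
Conditions: [Rh(cod)(OMe)]2 (1 mol%), Xantphos (2 mol%), 3-methoxybenzoic acid (5 mol%), norbornadiene (3 equiv), THF, 60 °C
Reagents that add atoms: none
Why: Rhodium-catalysed transfer hydroformylation run in the dehydroformylation direction: acyl C–H activation, CO de-insertion and β-hydride elimination release the terminal olefin while H2 and CO pass to the strained acceptor, which also intercepts the rhodium hydride before it can move the new double bond into the stereocentre, whose configuration is unchanged (the descriptor changes from R to S only because the priorities change).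

Step 6
Reactants: 5 [(2R,3R)-3-[(3R)-3-ethenyl-4-hydroxy-4-methylpentyl]-3-methyloxiran-2-yl]methanol; 8 (3S)-5-bromo-3-methylpent-1-ene
Product: 10 (2S,3R,6R)-6-ethenyl-3,7-dimethyl-2-[(3S)-3-methylpent-4-en-1-yl]octane-1,3,7-triol, via Grignard reagent 9 (not isolated)
Conditions: 8, Mg, THF, rt; 5 pre-treated with MeMgBr (2.0 equiv), THF, −40 °C; then CuI (10 mol%) and the solution of 9 (1.5 equiv), −40 → 0 °C; aq. NH4Cl
Reagents that add atoms: none
Why: Copper-catalysed Grignard opening of a 2,3-epoxy alcohol: because C3 is fully substituted the alkylcuprate attacks C2 of the magnesium alkoxide with inversion, which sets C1 as S next to the Sharpless-derived 10R tertiary carbinol (the anti pair that becomes the trans ring fusion) and brings in C4 with its configuration from the chiral pool.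

Step 7
Reactants: 10 (2S,3R,6R)-6-ethenyl-3,7-dimethyl-2-[(3S)-3-methylpent-4-en-1-yl]octane-1,3,7-triol
Product: 11 (2R,3R,6R)-6-ethenyl-3,7-dihydroxy-3,7-dimethyl-2-[(3S)-3-methylpent-4-en-1-yl]octanal
Conditions: TEMPO (10 mol%), PhI(OAc)2 (1.1 equiv), CH2Cl2, 0 °C → rt
Reagents that add atoms: none
Why: Oxoammonium (TEMPO) oxidation is selective for the primary alcohol over the two tertiary alcohols and the olefins, and its near-neutral conditions should leave the α-stereocentre of the β-hydroxy aldehyde intact (the descriptor at that carbon changes to R by priority only).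

Step 8
Reactants: 12 phloroisobutyrophenone
Product: 13 isobutyrylfilicinic acid
Conditions: NaOMe (2.2 equiv), MeI (2.2 equiv), MeOH, 0 °C → rt; aq. HCl
Reagents that add atoms: iodomethane (CI)
Why: Dearomatising double C-methylation of the acylphloroglucinol anion, the classical route to acylfilicinic acids: the second methyl group enters at the ring carbon that already carries the first, which gives the gem-dimethyl triketone.

Step 9
Reactants: 11 (2R,3R,6R)-6-ethenyl-3,7-dihydroxy-3,7-dimethyl-2-[(3S)-3-methylpent-4-en-1-yl]octanal; 13 isobutyrylfilicinic acid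
Product: 15 (2R,3S)-2-[(3R)-3-ethenyl-4-hydroxy-4-methylpentyl]-7-hydroxy-2,6,6-trimethyl-3-[(3S)-3-methylpent-4-en-1-yl]-8-(2-methylpropanoyl)-2,3,4,6-tetrahydro-5H-chromen-5-one, via C-alkylated triketone 14 (not isolated)
Conditions: Hantzsch ester (1.2 equiv), L-proline (10 mol%), CH2Cl2, rt; then PPTS (10 mol%), 4 Å molecular sieves, toluene, 50 °C
Reagents that add atoms: none
Why: Three-component reductive alkylation (Knoevenagel condensation at the only free ring CH of 13, then transfer hydrogenation of the alkylidene triketone by the Hantzsch ester) followed by acid-catalysed cyclodehydration through the six-membered hemiketal: no bond to C1 or C10 is broken, so both configurations are carried over and the anti pair from step 6 becomes the trans ring fusion, and the tertiary hydroxyl is expected to close on the carbonyl flanked by the acyl-bearing carbon, away from the quaternary C(CH3)2 centre, as in the natural congeners of this vinylogous ester.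

Step 10
Reactants: 15 (2R,3S)-2-[(3R)-3-ethenyl-4-hydroxy-4-methylpentyl]-7-hydroxy-2,6,6-trimethyl-3-[(3S)-3-methylpent-4-en-1-yl]-8-(2-methylpropanoyl)-2,3,4,6-tetrahydro-5H-chromen-5-one
Product: 16 CNP0564661.1
Conditions: second-generation Hoveyda–Grubbs catalyst [RuCl2(H2IMes)(=CH-C6H4-2-OiPr)] (10 mol%, two portions), 2,6-dichloro-1,4-benzoquinone (20 mol%), toluene (0.5 mM), 80 °C, argon sparge
Reagents that add atoms: none
Why: Ring-closing olefin metathesis by the Chauvin mechanism: a ruthenium alkylidene forms at the less hindered C4 vinyl group, adds across the C7 vinyl group in a [2+2] cycloaddition, and cycloreversion of the ruthenacyclobutane releases the C5=C6 olefin and ethene, whose removal pulls the equilibrium forward. The closest known reaction type is ring-closing metathesis of 1,11-dienes to cyclodecenes and ten-membered lactones whose arms are held close by an existing ring. The ten-membered ring closes by metathesis between the two terminal olefin carbons C5 and C6, both of which become endocyclic, so the exo/endo attack classification does not apply. No stereocentre is created; the Z geometry is expected under thermodynamic control, because a cis-cyclodecene trans-fused to the half-chair dihydropyran should be clearly less strained than its E isomer and the second-generation catalyst re-opens strained olefins. Ring closure must win over oligomerisation, which is secured by the trans-diequatorial arms on the adjacent carbons C10 and C1 and by high dilution with portionwise catalyst addition. Chemoselectivity is secured because the only other C=C bonds are tetrasubstituted, electron-poor enol olefins of the triketone, which ruthenium carbenes do not engage.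

Compound list
1 | geranyl acetate, (2E)-3,7-dimethylocta-2,6-dien-1-yl acetate | CC(=O)OC/C=C(\C)CCC=C(C)C | starting material
2 | (R)-6,7-epoxygeranyl acetate, (2E)-5-[(2R)-3,3-dimethyloxiran-2-yl]-3-methylpent-2-en-1-yl acetate | CC(=O)OC/C=C(\C)CC[C@H]1OC1(C)C | intermediate (not isolated)
3 | (R)-6,7-epoxygeraniol, (2E)-5-[(2R)-3,3-dimethyloxiran-2-yl]-3-methylpent-2-en-1-ol | OC/C=C(\C)CC[C@H]1OC1(C)C | intermediate
4 | (2E,6R)-6-ethenyl-3,7-dimethyloct-2-ene-1,7-diol | OC/C=C(\C)CC[C@@H](C(C)(C)O)C=C | intermediate
5 | [(2R,3R)-3-[(3R)-3-ethenyl-4-hydroxy-4-methylpentyl]-3-methyloxiran-2-yl]methanol | OC[C@H]1O[C@]1(C)CC[C@@H](C(C)(C)O)C=C | intermediate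
6 | (R)-citronellyl bromide, (6R)-8-bromo-2,6-dimethyloct-2-ene | BrCC[C@H](C)CCC=C(C)C | starting material
7 | (4R)-6-bromo-4-methylhexanal | BrCC[C@H](C)CCC=O | intermediate
8 | (3S)-5-bromo-3-methylpent-1-ene | BrCC[C@H](C)C=C | intermediate
9 | [(3S)-3-methylpent-4-en-1-yl]magnesium bromide | Br[Mg]CC[C@H](C)C=C | intermediate (not isolated)
10 | (2S,3R,6R)-6-ethenyl-3,7-dimethyl-2-[(3S)-3-methylpent-4-en-1-yl]octane-1,3,7-triol | OC[C@H](CC[C@H](C)C=C)[C@](C)(O)CC[C@@H](C(C)(C)O)C=C | intermediate
11 | (2R,3R,6R)-6-ethenyl-3,7-dihydroxy-3,7-dimethyl-2-[(3S)-3-methylpent-4-en-1-yl]octanal | O=C[C@H](CC[C@H](C)C=C)[C@](C)(O)CC[C@@H](C(C)(C)O)C=C | intermediate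
12 | phloroisobutyrophenone, 2-methyl-1-(2,4,6-trihydroxyphenyl)propan-1-one | CC(C)C(=O)c1c(O)cc(O)cc1O | starting material
13 | isobutyrylfilicinic acid, 3,5-dihydroxy-6,6-dimethyl-4-(2-methylpropanoyl)cyclohexa-2,4-dien-1-one (tautomer of 2-isobutyryl-4,4-dimethylcyclohexane-1,3,5-trione) | CC(C)C(=O)C1=C(O)C(C)(C)C(=O)C=C1O | intermediate
14 | 2-[(2S,3R,6R)-6-ethenyl-3,7-dihydroxy-3,7-dimethyl-2-[(3S)-3-methylpent-4-en-1-yl]octyl]-3,5-dihydroxy-6,6-dimethyl-4-(2-methylpropanoyl)cyclohexa-2,4-dien-1-one | CC(C)C(=O)C1=C(O)C(C)(C)C(=O)C(C[C@H](CC[C@H](C)C=C)[C@](C)(O)CC[C@@H](C(C)(C)O)C=C)=C1O | intermediate (not isolated)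
15 | (2R,3S)-2-[(3R)-3-ethenyl-4-hydroxy-4-methylpentyl]-7-hydroxy-2,6,6-trimethyl-3-[(3S)-3-methylpent-4-en-1-yl]-8-(2-methylpropanoyl)-2,3,4,6-tetrahydro-5H-chromen-5-one | CC(C)C(=O)C1=C(O)C(C)(C)C(=O)C2=C1O[C@](C)(CC[C@@H](C(C)(C)O)C=C)[C@@H](CC[C@H](C)C=C)C2 | intermediate
16 | CNP0564661.1: (1S,4S,7R,10R,5Z) ten-membered carbocycle trans-fused at C1–C10 to the dihydropyran of the 7-hydroxy-6,6-dimethyl-8-isobutyryl-chromen-5-one core, with C4 methyl, C7 2-hydroxypropan-2-yl and C10 methyl | CC(C)C(=O)C1=C(O)C(C)(C)C(=O)C2=C1O[C@]1(C)CC[C@@H](C(C)(C)O)/C=C\[C@@H](C)CC[C@H]1C2 | target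

Total step count: 10. Longest linear sequence: 7 steps (steps 1, 2, 3, 6, 7, 9, 10, from geranyl acetate).

Steps most likely to fail

Step 10 (ring-closing metathesis). Intermolecular metathesis may outrun closure of the strained ring, the hindered vinyl group next to the carbinol carbon may engage too slowly, ruthenium hydrides may migrate the double bonds, or the E olefin may form. The fallback sets out from 15: both vinyl groups are cleaved (OsO4 cat., NaIO4, 2,6-lutidine, dioxane–water) to the dialdehyde F1, and the C5=C6 bond is then formed by intramolecular McMurry coupling with low-valent titanium (TiCl3(DME)1.5, Zn–Cu couple, DME, reflux, slow addition), a carbonyl coupling known to close germacrane-size rings. It comes back to the route at 16; olefin isomers would have to be separated.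

Step 9 (pyran annulation). C1 may epimerise through enamine or enol formation of the α-branched β-hydroxy aldehyde, the tertiary hydroxyl may be lost by β-elimination, the alkylidene intermediate may be captured by an intramolecular hetero-Diels–Alder reaction with the C4 vinyl group, or the ring may close through the carbonyl oxygen next to the gem-dimethyl carbon. The fallback sets out from triol 10 and avoids any aldehyde or alkylidene: selective iodination of the primary alcohol (I2, PPh3, imidazole, CH2Cl2, 0 °C) gives the primary iodide F2, which alkylates the dianion of 13 at its free ring carbon (NaOMe, MeOH, 50 °C) in an SN2 reaction. It comes back to the route at 14, which is cyclised to 15 by the acid stage of step 9.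

Step 5 (dehydroformylation). Re-addition of rhodium hydride may move the double bond inward, with loss of the terminal position and of the C4 stereocentre, or simple decarbonylation to the alkane may compete. The fallback sets out from aldehyde 7: Pinnick oxidation (NaClO2, NaH2PO4, 2-methylbut-2-ene, t-BuOH–water) gives (4R)-6-bromo-4-methylhexanoic acid F3, and Kochi oxidative decarboxylation (Pb(OAc)4, Cu(OAc)2 cat., pyridine, benzene, 80 °C) turns the CH2CH2CO2H end into the vinyl group. It comes back to the route at 8.

Further compounds
F1 | step 10 | dialdehyde of 15 with both vinyl groups cleaved to formyl groups (C5 and C6 as CHO) | CC(C)C(=O)C1=C(O)C(C)(C)C(=O)C2=C1O[C@](C)(CC[C@@H](C(C)(C)O)C=O)[C@@H](CC[C@H](C)C=O)C2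
F2 | step 9 | (3R,6R,7R,10S)-3-ethenyl-7-(iodomethyl)-2,6,10-trimethyldodec-11-ene-2,6-diol | IC[C@H](CC[C@H](C)C=C)[C@](C)(O)CC[C@@H](C(C)(C)O)C=C
F3 | step 5 | (4R)-6-bromo-4-methylhexanoic acid | BrCC[C@H](C)CCC(=O)O
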